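**The problem**

Target 21 is an open-chain bis(bibenzyl) with four benzene rings in a row. Ring A (3-methoxyphenyl) is tied to ring B by a CH2CH2 tether, ring B to ring C through a diaryl ether oxygen, and ring C to ring D (3-hydroxyphenyl) by a second CH2CH2 tether. There is no stereocentre and no ring fusion, so no centre can steer another; every selectivity question is one of regiochemistry and of telling oxygens apart. Ring B is 1,3,4-trisubstituted, with the tether at C1, the aryloxy group at C3 and the free hydroxyl at C4, a catechol whose two oxygens end in different states. Of the peripheral oxygens one stays methylated (ring A) and two must be freed (ring B C4, ring D), so a global Lewis-acid ether cleavage is excluded and the two hydroxyls need groups that leave under conditions an aryl methyl ether ignores. The four benzylic CH2 groups and the electron-rich rings rule out radical halogenation and strong oxidants late in the route. The two reactive intermediates, a terminal aryl ynol ether (acid, prolonged heat) and an enol-ester-bearing 2-pyrone (base, nucleophiles), need neutral handling. The enabling feature is ring B itself: C4 (OH) and C3 (OAr) are adjacent, C1 carries the chain para to C4, and C2, C5 and C6 carry hydrogen. That is the pattern obtained when C3 (oxygenated) and C6 (alkylated) of a 2-pyrone are bridged by an alkyne bearing oxygen on one carbon and hydrogen on the other, and the lactone bridge is then expelled.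

**Retrosynthesis**

21 to 20. The last cut is at the O–acetyl bond on the ring B oxygen and the O–CH2OMe bond on the ring D oxygen. The acetate is what the pyrone chemistry delivers. A methoxymethyl acetal is chosen for ring D because it leaves in the same acidic methanolysis; a benzyl ether would cost a separate hydrogenolysis, and a silyl ether would be at risk in the hot carbonate step that makes 16. Precursor 20 differs from 21 only by these two groups, and the forward step must spare the aryl methyl ether and the diaryl ether, which dilute acid does.

20 to 7 and 18 (key disconnection). Ring B is opened at C1–C2 and C3–C4, which returns it to the acetoxypyrone 7 (ring A, tether, C1, C4, C5, C6 of ring B and the C4 oxygen) and the aryl ynol ether 18 (C2 and C3 of ring B, the ether oxygen, rings C and D). The neighbouring cut at the C3–O ether bond would require a copper-mediated coupling at an oxygen-flanked position of a catechol that must first be differentiated; cuts in the tethers leave that problem untouched. Here the ether oxygen is attached to carbon before ring B exists, and both ring B oxygens arrive differentiated. The two precursors are of nearly equal size and contain no bond between the two halves of the molecule. The forward reaction must proceed through the bridged lactone 19 with the aryloxy carbon bonding to pyrone C3, and 18 must survive the temperature needed.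

7 to 5. The lactone C–O bond and the enol acetate are cut, giving the 2,5-dioxo acid 6 and, behind it, its tert-butyl ester 5. This is the classical enol-lactone disconnection of a δ-keto acid; the α-keto group supplies the C3 oxygen and the second ring double bond by enolisation. The tert-butyl ester is preferred to an ethyl ester because it is removed by acid, so the base-sensitive 1,4-dicarbonyl array never sees hydroxide. Precursor 5 is acyclic, and the forward step must close the six-membered lactone and not a five-membered ring.

5 to 1 and 2. The C2 carbonyl is traced back to the C=CH2 group of 4 (oxidative cleavage). Bond C3–C4 of the chain is then cut between the methyl carbon of ketone 1 and the allylic carbon of the bromomethyl acrylate 2. An α-halo α-keto ester as direct electrophile would be attacked at its ketone by the enolate 3; the acrylate is a masked form that alkylates cleanly. Both components are purchasable, and the forward reaction needs kinetic enolisation of 1 at the methyl group.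

18 to 13 and 14. The C≡C bond of 18 is derived from the dichlorovinyl ether 16 by elimination and halogen–metal exchange through 17. The O–vinyl bond of 16 comes from phenol 13 and trichloroethylene 14 through dichloroacetylene 15. This two-operation sequence is the shortest established access to a terminal aryl ynol ether from a phenol, and it places the two future ring B carbons on oxygen without any arene chemistry. It requires a single free phenol in 13 and a ring D protecting group stable to carbonate and to butyllithium.

13 to 9 and 10. The C–D tether is cut at its central bond as a stilbene, 12, made by Wittig reaction of aldehyde 9 with the ylide 11 from salt 10. A benzyl ether on ring C and the acetal on ring D are chosen so that one hydrogenation saturates the alkene and frees only the ring C phenol. Aldehyde 9 comes from 3-hydroxybenzaldehyde 8 by acetal protection.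

**Roads not taken**

Alternative 1: Ring C is built instead of ring B. Its C2'–C3' and C4'–C5' bonds are cut to the 2-aryloxybuta-1,3-diene A1, which carries rings A and B, and the ethynyl ketone A2, which carries ring D. The forward key step is a normal-demand Diels–Alder reaction giving the 1,4-cyclohexadiene A3.
- Merits: the ynone is a strongly activated dienophile, and the 1,4-orientation of 2-donor dienes with acetylenic ketones is dependable. The cycloaddition itself is therefore better precedented and probably milder than the one chosen here.
- Weak points: A3 is at the wrong oxidation level twice. The ring must be dehydrogenated to the arene and the ketone oxygen removed to make the second CH2 of the tether. A1 requires the complete ring A/B phenol with its catechol already differentiated by classical means, and 2-oxygenated dienes of this kind polymerise readily. A2 has a doubly activated methylene that can isomerise to the allenyl ketone.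
- Comparison: Alternative 1 is stronger in the reliability of the ring-forming event. Against that, the chosen plan delivers ring B aromatic and at the final oxidation level, needs no deoxygenation, and creates the oxygen differentiation of ring B in the ring-forming step.

Alternative 2: Ring B is again built, but from acyclic carbonyl compounds. Bonds C2–C3 and C5–C6 of a cyclohexenone (numbered from the carbonyl carbon) are cut to the aryloxyacetone A4 (rings C and D) and the 2-substituted acrolein A5 (ring A). Forward, amine-catalysed Michael addition of the aryloxy-bearing carbon of A4 to A5 and aldol condensation by the methyl group give cyclohexenone A6 as a diastereomer mixture. Dehydrogenation then gives the ring B phenol.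
- Merits: inexpensive components, no sensitive alkyne, and the C4 oxygen arrives as a ketone that becomes the free phenol without a protecting group. In cost, and in the robustness of the intermediates toward handling, this road is better than the chosen one.
- Weak points: the wanted constitution requires the more substituted, aryloxy-bearing α-carbon to be the Michael donor, whereas enamine formation favours the methyl side. α-Branched acroleins are sluggish and polymerisation-prone acceptors. A6 must be oxidised to the arene in the presence of four benzylic CH2 groups and a benzyl ether, in a ring that could also aromatise by losing the aryloxy group.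
- Comparison: the step count after the key step is similar to the chosen plan. The chosen plan sets against the cheaper inputs a ring that closes with a mechanistically defined orientation and needs no oxidation.

Alternative 3: The C–D tether is cut at both aryl–alkyne bonds. The pieces are the aryl iodide A7 (rings A, B and C with the ether already in place), the aryl bromide A8 (ring D) and propiolic acid A9 as a two-carbon linchpin. Forward, a one-pot Sonogashira coupling and decarboxylative coupling under one palladium–phosphine catalyst give the diarylalkyne A10. A single hydrogenation then reduces the alkyne and removes both benzyl groups.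
- Merits: each operation has close precedent, the coupling is catalytic and convergent, and the endgame is one step. In certainty of execution this is the best of the four routes.
- Weak points: the key step makes only the tether, which a Wittig reaction makes as well. The diaryl ether and the 1,3,4-pattern of ring B are pushed back into the synthesis of A7, where the copper-mediated coupling on a differentiated catechol returns, together with a second tether construction.
- Comparison: Alternative 3 is lower in risk. The chosen plan sets against it that one step creates ring B, its ether linkage and its oxygen differentiation from two fragments of equal size, so no hindered aryl–oxygen coupling is needed; it pays for this with an untested cycloaddition, for which a conventional fallback is given.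

Key step: step 9

Assumption: the bromomethyl acrylate 2 and the Wittig salt 10 are treated as purchased reagents; the alkene geometry of 12 is immaterial because step 6 saturates it.

**Route**

Step 1
Reactants: 1 4-(3-methoxyphenyl)butan-2-one; 2 tert-butyl 2-(bromomethyl)prop-2-enoate
Product: 4 tert-butyl 7-(3-methoxyphenyl)-2-methylidene-5-oxoheptanoate, via lithium enolate 3 (not isolated)
Conditions: LiN(iPr)2 (1.05 equiv), THF, −78 °C, slow addition of 1; then 2 (1.2 equiv), −78 °C
Reagents that add atoms: none
Why: Kinetic deprotonation of a methyl alkyl ketone by a hindered lithium amide takes the methyl proton; the terminal enolate is allylated by the bromomethyl acrylate (addition–elimination) fast enough at −78 °C to outrun enolate equilibration. Enolate alkylation.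

Step 2
Reactants: 4 tert-butyl 7-(3-methoxyphenyl)-2-methylidene-5-oxoheptanoate
Product: 5 tert-butyl 7-(3-methoxyphenyl)-2,5-dioxoheptanoate
Conditions: O3, CH2Cl2/MeOH, −78 °C, Sudan Red 7B as end-point indicator; then Me2S, −78 °C to rt
Reagents that add atoms: ozone ([O-][O+]=O)
Why: Ozonolysis of a 2-substituted acrylate is the standard unmasking of an α-keto ester; the alkene should be consumed well before the anisole ring, and the indicator dye marks the point at which the gas is stopped.

Step 3
Reactants: 5 tert-butyl 7-(3-methoxyphenyl)-2,5-dioxoheptanoate
Product: 7 acetoxypyrone 6-[2-(3-methoxyphenyl)ethyl]-2-oxo-2H-pyran-3-yl acetate, via dioxo acid 6 (not isolated)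
Conditions: CF3CO2H/CH2Cl2 (1:4), 0 °C to rt; evaporate; then Ac2O, NaOAc, 90 °C
Reagents that add atoms: acetic anhydride (CC(=O)OC(C)=O)
Why: Acidolysis of the tert-butyl ester frees the dioxo acid without base; acetic anhydride then effects dehydrative enol lactonisation of the δ-keto acid (a standard enol lactone synthesis) and acetylates the enol of the α-keto lactone. The stability of the 2-pyrone should pull the sequence forward, as in the anhydride-mediated conversion of aldaric acids into 3-acetoxy-2-pyrone carboxylic acids.

Step 4
Reactants: 8 3-hydroxybenzaldehyde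
Product: 9 3-(methoxymethoxy)benzaldehyde
Conditions: MeOCH2Cl, iPr2NEt, CH2Cl2, 0 °C to rt
Reagents that add atoms: chloromethyl methyl ether (COCCl)
Why: O-Alkylation of a phenol by an α-chloro ether, a routine acetal protection; the acetal is stable to all basic, organometallic and hydrogenation steps that follow.

Step 5
Reactants: 9 3-(methoxymethoxy)benzaldehyde; 10 [4-(benzyloxy)benzyl]triphenylphosphonium chloride
Product: 12 1-(benzyloxy)-4-{2-[3-(methoxymethoxy)phenyl]ethenyl}benzene (E/Z mixture), via phosphorus ylide 11 (not isolated)
Conditions: 10, NaN(SiMe3)2, THF, 0 °C; then 9, 0 °C to rt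
Reagents that add atoms: none
Why: Wittig reaction of a semi-stabilised benzylic ylide with an aromatic aldehyde, the standard bibenzyl precursor synthesis; both alkene isomers converge in step 6.

Step 6
Reactants: 12 1-(benzyloxy)-4-{2-[3-(methoxymethoxy)phenyl]ethenyl}benzene (E/Z mixture)
Product: 13 4-{2-[3-(methoxymethoxy)phenyl]ethyl}phenol
Conditions: H2 (1 atm), 10% Pd/C, EtOAc/EtOH, rt
Reagents that add atoms: none
Why: Catalytic hydrogenation saturates the stilbene and hydrogenolyses the benzyl aryl ether in one operation, while the acetal on ring D is inert under neutral conditions; the two oxygens of the C/D unit thus emerge differentiated.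

Step 7
Reactants: 13 4-{2-[3-(methoxymethoxy)phenyl]ethyl}phenol; 14 trichloroethylene
Product: 16 1-{[(E)-1,2-dichloroethenyl]oxy}-4-{2-[3-(methoxymethoxy)phenyl]ethyl}benzene, via dichloroacetylene 15 (not isolated)
Conditions: K2CO3, DMF, 70 °C
Reagents that add atoms: none
Why: Carbonate dehydrochlorinates trichloroethylene in situ and the phenoxide adds anti to the resulting dichloroacetylene, the established synthesis of (E)-1,2-dichlorovinyl aryl ethers; the E geometry follows from this anti addition and disappears in step 8.

Step 8
Reactants: 16 1-{[(E)-1,2-dichloroethenyl]oxy}-4-{2-[3-(methoxymethoxy)phenyl]ethyl}benzene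
Product: 18 1-(ethynyloxy)-4-{2-[3-(methoxymethoxy)phenyl]ethyl}benzene, via lithium acetylide 17 (not isolated)
Conditions: n-BuLi (2.2 equiv), THF, −78 to −40 °C; then H2O, −78 °C; rapid filtration through basic Al2O3, used at once
Reagents that add atoms: none
Why: Two equivalents of butyllithium effect dehydrochlorination and lithium–chlorine exchange to the lithium acetylide, which water protonates; this is the standard dichlorovinyl ether route to ynol ethers. At −78 °C ortho-lithiation next to the acetal should not compete.

Step 9
Reactants: 7 acetoxypyrone 6-[2-(3-methoxyphenyl)ethyl]-2-oxo-2H-pyran-3-yl acetate; 18 1-(ethynyloxy)-4-{2-[3-(methoxymethoxy)phenyl]ethyl}benzene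
Product: 20 2-(4-{2-[3-(methoxymethoxy)phenyl]ethyl}phenoxy)-4-[2-(3-methoxyphenyl)ethyl]phenyl acetate, via bridged lactone 19 (not isolated)
Conditions: 18 (2 equiv, added in portions), BHT (cat.), PhMe, 120 °C, sealed tube
Reagents that add atoms: none
Why: Proposed new method: the closest known reaction type is the inverse-electron-demand Diels–Alder reaction of 2-pyrones with ynamines and ketene acetals followed by retro-[4+2] loss of CO2; an aryl ynol ether has not been shown as the 2π partner of a 3-acyloxy-6-alkyl-2-pyrone. Pyrone 7 reacts as the 4π component through C3–C6 and the alkyne of 18 as the 2π component, in an asynchronous addition that joins the nucleophilic terminal CH of 18 to the electrophilic C6 of 7 and the oxygen-bearing alkyne carbon to C3, giving the bridged lactone 19. Ring B is thereby closed by an intermolecular [4+2] cycloaddition, and 19 aromatises at once by cycloreversion of CO2, which makes the sequence irreversible. No stereocentre is created in 20; the two bridgehead centres of 19 are destroyed on aromatisation. The selectivity needed is regiochemical, with the aryloxy carbon next to the acetoxy carbon. It should follow from the polarisation of both partners (largest LUMO coefficient of the dienyl lactone at C6, largest HOMO coefficient of the ynol ether at the unsubstituted carbon), helped by the small CH terminus meeting the alkyl-bearing C6. An acyloxy and not an alkoxy group at C3 keeps the diene electron-poor, and an aryl ynol ether lacks the hydrogen needed for the retro-ene fragmentation to a ketene that limits alkyl ynol ethers, so it can be heated. Portionwise addition of excess 18 and a radical inhibitor should hold back alkyne oligomerisation.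

Step 10
Reactants: 20 2-(4-{2-[3-(methoxymethoxy)phenyl]ethyl}phenoxy)-4-[2-(3-methoxyphenyl)ethyl]phenyl acetate
Product: 21 2-{4-[2-(3-hydroxyphenyl)ethyl]phenoxy}-4-[2-(3-methoxyphenyl)ethyl]phenol (CNP0225725.0)
Conditions: HCl (ca. 2 M in MeOH), 45 °C
Reagents that add atoms: none
Why: Acid-catalysed methanolysis transesterifies the aryl acetate and cleaves the methoxymethyl acetal in the same flask; the aryl methyl ether, the diaryl ether and the bibenzyl tethers are inert to dilute acid.

**Compound list**

1 | 4-(3-methoxyphenyl)butan-2-one | COc1cccc(CCC(C)=O)c1 | starting material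
2 | tert-butyl 2-(bromomethyl)prop-2-enoate | C=C(CBr)C(=O)OC(C)(C)C | starting material
3 | lithium 4-(3-methoxyphenyl)but-1-en-2-olate | [Li]OC(=C)CCc1cccc(OC)c1 | intermediate (not isolated)
4 | tert-butyl 7-(3-methoxyphenyl)-2-methylidene-5-oxoheptanoate | COc1cccc(CCC(=O)CCC(=C)C(=O)OC(C)(C)C)c1 | intermediate
5 | tert-butyl 7-(3-methoxyphenyl)-2,5-dioxoheptanoate | COc1cccc(CCC(=O)CCC(=O)C(=O)OC(C)(C)C)c1 | intermediate
6 | 7-(3-methoxyphenyl)-2,5-dioxoheptanoic acid | COc1cccc(CCC(=O)CCC(=O)C(=O)O)c1 | intermediate (not isolated)
7 | 6-[2-(3-methoxyphenyl)ethyl]-2-oxo-2H-pyran-3-yl acetate | COc1cccc(CCc2ccc(OC(C)=O)c(=O)o2)c1 | intermediate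
8 | 3-hydroxybenzaldehyde | O=Cc1cccc(O)c1 | starting material
9 | 3-(methoxymethoxy)benzaldehyde | COCOc1cccc(C=O)c1 | intermediate
10 | [4-(benzyloxy)benzyl]triphenylphosphonium chloride | [Cl-].C(c1ccc(OCc2ccccc2)cc1)[P+](c1ccccc1)(c1ccccc1)c1ccccc1 | starting material
11 | [4-(benzyloxy)benzylidene]triphenylphosphorane | C(=P(c1ccccc1)(c1ccccc1)c1ccccc1)c1ccc(OCc2ccccc2)cc1 | intermediate (not isolated)
12 | 1-(benzyloxy)-4-{2-[3-(methoxymethoxy)phenyl]ethenyl}benzene (E/Z mixture, geometry not defined) | COCOc1cccc(C=Cc2ccc(OCc3ccccc3)cc2)c1 | intermediate
13 | 4-{2-[3-(methoxymethoxy)phenyl]ethyl}phenol | COCOc1cccc(CCc2ccc(O)cc2)c1 | intermediate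
14 | trichloroethylene | ClC=C(Cl)Cl | starting material
15 | dichloroacetylene | ClC#CCl | intermediate (not isolated)
16 | 1-{[(E)-1,2-dichloroethenyl]oxy}-4-{2-[3-(methoxymethoxy)phenyl]ethyl}benzene | Cl/C=C(/Cl)Oc1ccc(CCc2cccc(OCOC)c2)cc1 | intermediate
17 | [(4-{2-[3-(methoxymethoxy)phenyl]ethyl}phenoxy)ethynyl]lithium | [Li]C#COc1ccc(CCc2cccc(OCOC)c2)cc1 | intermediate (not isolated)
18 | 1-(ethynyloxy)-4-{2-[3-(methoxymethoxy)phenyl]ethyl}benzene | C#COc1ccc(CCc2cccc(OCOC)c2)cc1 | intermediate
19 | 5-(4-{2-[3-(methoxymethoxy)phenyl]ethyl}phenoxy)-1-[2-(3-methoxyphenyl)ethyl]-3-oxo-2-oxabicyclo[2.2.2]octa-5,7-dien-4-yl acetate (racemic; bridgehead configurations tied by the bicycle) | CC(=O)OC12C=CC(CCc3cccc(OC)c3)(OC1=O)C=C2Oc1ccc(CCc2cccc(OCOC)c2)cc1 | intermediate (not isolated)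
20 | 2-(4-{2-[3-(methoxymethoxy)phenyl]ethyl}phenoxy)-4-[2-(3-methoxyphenyl)ethyl]phenyl acetate | COc1cccc(CCc2ccc(OC(C)=O)c(Oc3ccc(CCc4cccc(OCOC)c4)cc3)c2)c1 | intermediate
21 | 2-{4-[2-(3-hydroxyphenyl)ethyl]phenoxy}-4-[2-(3-methoxyphenyl)ethyl]phenol | COc1cccc(CCc2ccc(O)c(Oc3ccc(CCc4cccc(O)c4)cc3)c2)c1 | target

**Step count and risks**

Total: 10 steps. Longest linear sequence: 7 steps (steps 4 to 10); the pyrone arm (steps 1 to 3) joins at step 9.

Step 9 (key step, the one carrying the new-method label).
- Most likely failure: thermal oligomerisation or adventitious hydration of the ynol ether outpaces a slow cycloaddition, because a 3-acyloxy-6-alkyl pyrone is a weaker acceptor than the ester-substituted pyrones of the precedent. Addition in the reverse orientation is the second possibility.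
- Fallback (known chemistry, from 13, rejoining at 21): phenol 13 is joined to commercial 4-(benzyloxy)-3-bromobenzaldehyde by an Ullmann ether synthesis (CuI, N,N-dimethylglycine, Cs2CO3, dioxane, 100 °C), giving 4-(benzyloxy)-3-(4-{2-[3-(methoxymethoxy)phenyl]ethyl}phenoxy)benzaldehyde F1. A Wittig reaction with the ylide from commercial (3-methoxybenzyl)triphenylphosphonium chloride and NaN(SiMe3)2 gives 1-(benzyloxy)-4-[2-(3-methoxyphenyl)ethenyl]-2-(4-{2-[3-(methoxymethoxy)phenyl]ethyl}phenoxy)benzene F2 as an E/Z mixture. Hydrogenation over 10% Pd/C saturates the alkene and removes the benzyl group, giving 2-(4-{2-[3-(methoxymethoxy)phenyl]ethyl}phenoxy)-4-[2-(3-methoxyphenyl)ethyl]phenol F3. The acidic methanolysis of step 10 then converts F3 into 21.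

Step 3.
- Most likely failure: diversion of the ring closure. The free dioxo acid can dehydrate through its C2 carbonyl in a Paal–Knorr-type furan closure, or be trapped as open-chain enol acetates, instead of lactonising through the carboxyl group.
- Fallback (from 1, rejoining at 7): C2 is masked as a dithiane so that only the carboxyl can close the ring.
 - The enolate 3 is aminomethylated with dimethyl(methylidene)ammonium iodide to 1-(dimethylamino)-5-(3-methoxyphenyl)pentan-3-one F4.
 - Methylation with MeI gives 5-(3-methoxyphenyl)-N,N,N-trimethyl-3-oxopentan-1-aminium iodide F5, which eliminates under aqueous NaHCO3 to the vinyl ketone 5-(3-methoxyphenyl)pent-1-en-3-one F6.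
 - Michael addition of ethyl 1,3-dithiane-2-carboxylate (NaOEt cat., EtOH) gives ethyl 2-[5-(3-methoxyphenyl)-3-oxopentyl]-1,3-dithiane-2-carboxylate F7.
 - LiOH hydrolysis gives 2-[5-(3-methoxyphenyl)-3-oxopentyl]-1,3-dithiane-2-carboxylic acid F8.
 - Ac2O/NaOAc closes the enol lactone 9-[2-(3-methoxyphenyl)ethyl]-8-oxa-1,5-dithiaspiro[5.5]undec-9-en-7-one F9.
 - Dithiane removal (MeI, CaCO3, aqueous MeCN) releases the ketone, whose stable enol form is 3-hydroxy-6-[2-(3-methoxyphenyl)ethyl]-2H-pyran-2-one F10; acetylation (Ac2O, pyridine) returns 7.

Step 8.
- Most likely failure: loss of the terminal ynol ether during isolation and storage, by acid-catalysed hydration to the aryl acetate or by oligomerisation.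
- Fallback (from 16, rejoining at 18): the lithium acetylide 17 is quenched with Me3SiCl instead of water, giving trimethyl[(4-{2-[3-(methoxymethoxy)phenyl]ethyl}phenoxy)ethynyl]silane F11, a form that can be chromatographed and stored. Fluoride (n-Bu4NF, wet THF, −40 °C) releases 18 immediately before step 9.

Step 1.
- Most likely failure: enolate equilibration during the alkylation, leading to attack at the internal α-carbon or to double alkylation.
- Fallback (from 1, rejoining at 4): condensation with 1,1-dimethylhydrazine gives 2-[4-(3-methoxyphenyl)butan-2-ylidene]-1,1-dimethylhydrazine F12. Hydrazone anions form at the less substituted carbon; deprotonation with LiN(iPr)2 and allylation with 2 gives tert-butyl 5-(2,2-dimethylhydrazinylidene)-7-(3-methoxyphenyl)-2-methylideneheptanoate F13. Two-phase hydrolysis with aqueous oxalic acid returns 4.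

**Further compounds**

F1 | step 9 | 4-(benzyloxy)-3-(4-{2-[3-(methoxymethoxy)phenyl]ethyl}phenoxy)benzaldehyde | O=Cc1ccc(OCc2ccccc2)c(Oc2ccc(CCc3cccc(OCOC)c3)cc2)c1
F2 | step 9 | 1-(benzyloxy)-4-[2-(3-methoxyphenyl)ethenyl]-2-(4-{2-[3-(methoxymethoxy)phenyl]ethyl}phenoxy)benzene (E/Z mixture) | COc1cccc(C=Cc2ccc(OCc3ccccc3)c(Oc3ccc(CCc4cccc(OCOC)c4)cc3)c2)c1
F3 | step 9 | 2-(4-{2-[3-(methoxymethoxy)phenyl]ethyl}phenoxy)-4-[2-(3-methoxyphenyl)ethyl]phenol | COc1cccc(CCc2ccc(O)c(Oc3ccc(CCc4cccc(OCOC)c4)cc3)c2)c1
F4 | step 3 | 1-(dimethylamino)-5-(3-methoxyphenyl)pentan-3-one | COc1cccc(CCC(=O)CCN(C)C)c1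
F5 | step 3 | 5-(3-methoxyphenyl)-N,N,N-trimethyl-3-oxopentan-1-aminium iodide | COc1cccc(CCC(=O)CC[N+](C)(C)C)c1.[I-]
F6 | step 3 | 5-(3-methoxyphenyl)pent-1-en-3-one | COc1cccc(CCC(=O)C=C)c1
F7 | step 3 | ethyl 2-[5-(3-methoxyphenyl)-3-oxopentyl]-1,3-dithiane-2-carboxylate | CCOC(=O)C1(CCC(=O)CCc2cccc(OC)c2)SCCCS1
F8 | step 3 | 2-[5-(3-methoxyphenyl)-3-oxopentyl]-1,3-dithiane-2-carboxylic acid | OC(=O)C1(CCC(=O)CCc2cccc(OC)c2)SCCCS1
F9 | step 3 | 9-[2-(3-methoxyphenyl)ethyl]-8-oxa-1,5-dithiaspiro[5.5]undec-9-en-7-one | O=C1OC(CCc2cccc(OC)c2)=CCC13SCCCS3
F10 | step 3 | 3-hydroxy-6-[2-(3-methoxyphenyl)ethyl]-2H-pyran-2-one | COc1cccc(CCc2ccc(O)c(=O)o2)c1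
F11 | step 8 | trimethyl[(4-{2-[3-(methoxymethoxy)phenyl]ethyl}phenoxy)ethynyl]silane | COCOc1cccc(CCc2ccc(OC#C[Si](C)(C)C)cc2)c1
F12 | step 1 | 2-[4-(3-methoxyphenyl)butan-2-ylidene]-1,1-dimethylhydrazine | COc1cccc(CCC(C)=NN(C)C)c1
F13 | step 1 | tert-butyl 5-(2,2-dimethylhydrazinylidene)-7-(3-methoxyphenyl)-2-methylideneheptanoate | COc1cccc(CCC(CCC(=C)C(=O)OC(C)(C)C)=NN(C)C)c1
A1 | alternative 1 | 1-(benzyloxy)-2-(buta-1,3-dien-2-yloxy)-4-[2-(3-methoxyphenyl)ethyl]benzene | C=CC(=C)Oc1cc(CCc2cccc(OC)c2)ccc1OCc1ccccc1
A2 | alternative 1 | 1-[3-(benzyloxy)phenyl]but-3-yn-2-one | C#CC(=O)Cc1cccc(OCc2ccccc2)c1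
A3 | alternative 1 | 2-[3-(benzyloxy)phenyl]-1-(4-{2-(benzyloxy)-5-[2-(3-methoxyphenyl)ethyl]phenoxy}cyclohexa-1,4-dien-1-yl)ethan-1-one | O=C(Cc1cccc(OCc2ccccc2)c1)C1=CCC(Oc2cc(CCc3cccc(OC)c3)ccc2OCc2ccccc2)=CC1
A4 | alternative 2 | 1-(4-{2-[3-(benzyloxy)phenyl]ethyl}phenoxy)propan-2-one | CC(=O)COc1ccc(CCc2cccc(OCc3ccccc3)c2)cc1
A5 | alternative 2 | 4-(3-methoxyphenyl)-2-methylidenebutanal | C=C(CCc1cccc(OC)c1)C=O
A6 | alternative 2 | 6-(4-{2-[3-(benzyloxy)phenyl]ethyl}phenoxy)-4-[2-(3-methoxyphenyl)ethyl]cyclohex-2-en-1-one (mixture of diastereomers) | O=C1C=CC(CCc2cccc(OC)c2)CC1Oc1ccc(CCc2cccc(OCc3ccccc3)c2)cc1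
A7 | alternative 3 | 1-(benzyloxy)-2-(4-iodophenoxy)-4-[2-(3-methoxyphenyl)ethyl]benzene | COc1cccc(CCc2ccc(OCc3ccccc3)c(Oc3ccc(I)cc3)c2)c1
A8 | alternative 3 | 1-(benzyloxy)-3-bromobenzene | Brc1cccc(OCc2ccccc2)c1
A9 | alternative 3 | propiolic acid | C#CC(=O)O
A10 | alternative 3 | 1-(benzyloxy)-2-(4-{[3-(benzyloxy)phenyl]ethynyl}phenoxy)-4-[2-(3-methoxyphenyl)ethyl]benzene | COc1cccc(CCc2ccc(OCc3ccccc3)c(Oc3ccc(C#Cc4cccc(OCc5ccccc5)c4)cc3)c2)c1
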